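- where most of what was charged as J, at 40 h is found (Q / J)
- the largest share itself, whichever of these holds it, in percent of the J charged

| setting | Wednesday's | Tuesday's | flask |
|---|---|---|---|
| J | 0.10 M | 0.10 M | 0.10 M |
| Z | 14 mM | 22 mM | 10 mM |
| remark | run made earlier | run made earlier |  |
| time |  |  | 40 h |

| run | time / h | J / % | Q / % |
|---|---|---|---|
| Wednesday's | 5.00 | 81.7 | 17.5 |
| Wednesday's | 15.0 | 39.4 | 62.8 |
| Wednesday's | 25.0 | 14.9 | 82.8 |
| Wednesday's | 40.0 | 7.2 | 91.7 |
| Tuesday's | 5.00 | 75.8 | 25.7 |
| Tuesday's | 15.0 | 22.9 | 77.3 |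
| Tuesday's | 25.0 | 8.8 | 91.3 |
| Tuesday's | 40.0 | 6.3 | 93.3 |

(readings scatter by 1 percentage point)

In a one-step world with a constant rate, the excess of J over its floor shrinks in a pseudo-first-order way, so the logarithm of starting excess over present excess grows straight with time. J flattens late in Tuesday's run, so its last reading, 6.3 %, serves as the floor. Dividing that logarithm by the charged [Z] gives a drive per mM. At 15.0 h the drive is 0.0743 /mM on Wednesday and 0.0787 /mM on Tuesday; at 25.0 h it is 0.171 /mM and 0.165 /mM. Read so, the two runs lie close together at both times. Continuing the mean rise in a straight line gives the drive per mM of Z at 40 h, 0.304 /mM. For the new flask, with 10 mM of Z, this reckoning gives J 10.8 % and Q 89.2 %.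

The weak link is the straight extension, so the answer goes back in. On Wednesday's charge the drive gives J 7.62 %, against that run's last reading 7.2 %, which went into neither the floor nor the drive.

The forecast, taking a floor of about 6 %, said “The rate is therefore about first order in Z.” It named Q at 89 %, between 85.5 % and 91.5 %.

The flask holds 88.4 % as Q and 11.6 % as J, which reads back as a drive of 0.287 /mM. At 40.0 h the flask makes Q 1.60 times as fast as it uses Q up, so Q is still rising there. Left until 400 h, the flask stands at 92.6 % Q.

    Q + L → J + L, rate k1*[L] as long as [Q] is above zero (k = 2.00 × 10⁻⁵ /s)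
    J + X → L + Q (k = 0.00870 /M/s)
    J + L → Q + L, rate k3*[L]*[J] (k = 0.00270 /M/s)
    Z → X (k = 3.10 × 10⁻⁵ /s)
    X ⇌ G (K = 2.70, k = 5.20 × 10⁻⁵ /s)

A neighbour flask charged with 0.0025 M of Z and read at the same time should, by the same drive, hold J 50.1 %. It holds 50.7 % J and 49.3 % Q.

(The numbers in the tables were computed on assumed constants.)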